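**Strategy.** The route rests on forming ring A last, by disconnecting C8–C8a and C4a–C5. One benzannulation builds the phloroglucinol-type ring A on the C4a=C8a enol-ether double bond of a preformed, enantiopure ring C. The prenyl-bearing nucleophilic terminus of a 1-methoxy-1,3-bis(silyloxy)diene bonds to C8a, the O1-bearing beta carbon of a bromo enone; the ketene-acetal carbon bonds to C4a; loss of HBr, methanol and silanol aromatises. The feature exploited is that prenylated C8 must adjoin O1-bearing C8a in ring A. The precursor is a (2R,3R)-2-aryl-3-silyloxy-5-bromo-2,3-dihydropyran-4-one that already carries ring B and both stereocentres. Silyl ethers at O3 and O4' allow a base-free, one-step end-game.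

Key step: step 10

Abbreviations: prenyl = 3-methylbut-2-en-1-yl; Ar = 4-(tert-butyldimethylsilyloxy)-3-prenylphenyl; TBS = tert-butyldimethylsilyl; TMS = trimethylsilyl. Ring positions of the target are given in flavonoid numbering (O1, C2, C3, C4, C4a, C5–C8, C8a).

Assumption: the (S)-BINOL/Ti(OiPr)4 catalyst is taken to attack the aryl aldehyde on the face that gives the 2S dihydropyranone, as with benzaldehyde (if not, (R)-BINOL is used); the bis(silyloxy)diene is drawn as its expected 1E,3Z isomer, and its geometry is erased on aromatisation.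

**Route**

Step 1
Reactants: 1 4-hydroxybenzaldehyde; 2 prenyl bromide (1-bromo-3-methylbut-2-ene)
Product: 3 4-hydroxy-3-prenylbenzaldehyde
Conditions: KOH, H2O, rt
Reagents that add atoms: none
Why: Ortho C-alkylation of the ambident phenoxide by the allylic bromide in water, where hydrogen bonding to oxygen diverts SN2 attack to carbon; the two ortho positions are equivalent, and O-prenyl ether and dialkylated material are removed by chromatography.

Step 2
Reactants: 3 4-hydroxy-3-prenylbenzaldehyde
Product: 4 4-(tert-butyldimethylsilyloxy)-3-prenylbenzaldehyde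
Conditions: TBSCl, imidazole, DMF, rt
Reagents that add atoms: tert-butyldimethylsilyl chloride, CC(C)(C)[Si](C)(C)Cl
Why: Imidazole-mediated silylation of a phenol; the aryl TBS ether should tolerate the Lewis acids, the amide base at low temperature and NBS used later, and falls to fluoride at the end.

Step 3
Reactants: 4 4-(tert-butyldimethylsilyloxy)-3-prenylbenzaldehyde; 5 (E)-1-methoxy-3-(trimethylsilyloxy)buta-1,3-diene
Product: 7 (2S)-2-Ar-2,3-dihydro-4H-pyran-4-one, via Mukaiyama aldol silyl ether 6 (not isolated)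
Conditions: (S)-BINOL (20 mol %), Ti(OiPr)4 (10 mol %), 4 Å MS, Et2O, −20 °C; then TFA (cat.), CH2Cl2, 0 °C
Reagents that add atoms: none
Why: BINOL–titanium catalysed hetero-Diels–Alder reaction of an aromatic aldehyde with a 1-alkoxy-3-silyloxydiene, which runs as an enantioselective Mukaiyama aldol addition followed by acid-induced 6-endo oxa-Michael closure with loss of methanol; C2 is set by the chiral titanium complex, which blocks one face of the bound aldehyde.

Step 4
Reactants: 7 (2S)-2-Ar-2,3-dihydro-4H-pyran-4-one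
Product: 9 (2R,3R)-2-Ar-3-hydroxy-2,3-dihydro-4H-pyran-4-one (2,3-trans), via sodium enolate 8 (not isolated)
Conditions: NaHMDS, THF, −78 °C; then 2-(phenylsulfonyl)-3-phenyloxaziridine, −78 °C; NH4Cl (aq)
Reagents that add atoms: 2-(phenylsulfonyl)-3-phenyloxaziridine, O=S(=O)(c1ccccc1)N1OC1c1ccccc1
Why: Enolate alpha-hydroxylation with an N-sulfonyloxaziridine: kinetic deprotonation at C3 gives the cross-conjugated enolate, and oxygen is delivered to C3 on the face opposite the neighbouring C2 aryl group, which sets the 2,3-trans (3R) centre, also the more stable diequatorial arrangement, while the oxaziridine leaves the prenyl double bond alone.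

Step 5
Reactants: 9 (2R,3R)-2-Ar-3-hydroxy-2,3-dihydro-4H-pyran-4-one
Product: 10 (2R,3R)-2-Ar-3-(tert-butyldimethylsilyloxy)-2,3-dihydro-4H-pyran-4-one
Conditions: TBSOTf, 2,6-lutidine, CH2Cl2, −78 → 0 °C
Reagents that add atoms: tert-butyldimethylsilyl triflate, CC(C)(C)[Si](C)(C)OS(=O)(=O)C(F)(F)F
Why: O-Silylation of a secondary alpha-hydroxy ketone with a silyl triflate and a hindered pyridine base at low temperature, which does not touch C3; a silyl ether rather than an ester is placed on O3 so that the end-game needs fluoride only and no base.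

Step 6
Reactants: 10 (2R,3R)-2-Ar-3-(tert-butyldimethylsilyloxy)-2,3-dihydro-4H-pyran-4-one
Product: 11 (2R,3R)-2-Ar-5-bromo-3-(tert-butyldimethylsilyloxy)-2,3-dihydro-4H-pyran-4-one
Conditions: NBS (1.05 equiv), NaHCO3, CH2Cl2, 0 °C, dark
Reagents that add atoms: N-bromosuccinimide, O=C1CCC(=O)N1Br
Why: Electrophilic alpha-bromination of a vinylogous ester (beta-alkoxy enone): pyranone C5 is the only enol-ether beta carbon and the bromo oxocarbenium ion loses its C5 proton to succinimide anion, whereas under anhydrous, buffered, dark conditions the isolated prenyl double bond has no nucleophile to trap a bromonium ion and should react more slowly.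

Step 7
Reactants: 12 methyl acetoacetate; 2 prenyl bromide
Product: 14 methyl 7-methyl-3-oxooct-6-enoate, via acetoacetate dianion 13 (not isolated)
Conditions: LDA (2.1 equiv), THF, 0 °C; then 2, 0 °C → rt; NH4Cl (aq)
Reagents that add atoms: none
Why: Gamma-alkylation of the acetoacetate dianion, in which the more basic terminal carbanion displaces bromide from the primary allylic carbon by SN2 and gives the linear prenylated keto ester.

Step 8
Reactants: 14 methyl 7-methyl-3-oxooct-6-enoate
Product: 15 methyl (2Z)-7-methyl-3-(trimethylsilyloxy)octa-2,6-dienoate (double-bond geometry of no consequence)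
Conditions: TMSCl, Et3N, hexane, rt
Reagents that add atoms: trimethylsilyl chloride, C[Si](C)(C)Cl
Why: Silyl enol ether formation by O-silylation of the enol form of the beta-keto ester with TMSCl and Et3N.

Step 9
Reactants: 15 methyl (2Z)-7-methyl-3-(trimethylsilyloxy)octa-2,6-dienoate
Product: 17 (1E,3Z)-1-methoxy-7-methyl-1,3-bis(trimethylsilyloxy)octa-1,3,6-triene, via lithium dienolate 16 (not isolated)
Conditions: LDA, THF, −78 °C; then TMSCl, −78 °C → rt; used crude after filtration under argon
Reagents that add atoms: trimethylsilyl chloride, C[Si](C)(C)Cl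
Why: Gamma-deprotonation of the 3-silyloxy enoate to the ester dienolate followed by O-silylation, the standard second stage in the preparation of 1-alkoxy-1,3-bis(silyloxy)dienes.

Step 10
Reactants: 11 (2R,3R)-2-Ar-5-bromo-3-(tert-butyldimethylsilyloxy)-2,3-dihydro-4H-pyran-4-one; 17 (1E,3Z)-1-methoxy-7-methyl-1,3-bis(trimethylsilyloxy)octa-1,3,6-triene
Product: 20 3-O-TBS-4'-O-TBS-lespedezaflavanone C [(2R,3R)-2-Ar-3-(tert-butyldimethylsilyloxy)-5,7-dihydroxy-8-prenylchroman-4-one], via bromo ketal cycloadduct 18 (not isolated), via 7-O-trimethylsilyl arene 19 (not isolated)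
Conditions: 17 (2.5 equiv), TMSOTf (0.2 equiv), 2,6-di-tert-butyl-4-methylpyridine, CH2Cl2, −78 → 0 °C; then Et3N, 0 °C → rt; then citric acid, MeOH/H2O
Reagents that add atoms: none
Why: Proposed new method: TMSOTf silylates the C4 carbonyl and turns the bromo vinylogous ester into an oxocarbenium ion electrophilic at C8a, the prenyl-bearing diene terminus adds there (vinylogous Mukaiyama–Michael addition, C8–C8a), and the bromo silyl enol ether carbon C4a then closes on the silyl carboxonium carbon C5 (C4a–C5), which amounts to a stepwise polar [4+2] cycloaddition. The mixed ketal at C5 collapses with loss of MeOSiMe3, ring A enolises, and Et3N takes HBr across C4a–C8a from the resulting 4a-bromo-4a,8a-dihydroarene with aromatisation as the driving force, the aryl trimethylsilyl ether being hydrolysed at work-up. The closest known reactions are the benzannulation of halo-quinones with 1-alkoxy-1,3-bis(silyloxy)dienes and the TMSOTf-promoted addition of such dienes to chromones, whereas a 5-bromo-2,3-dihydropyran-4-one has not served as the two-carbon partner. Ring A closes in a 6-(enolexo)-exo-trig mode (suprafacially on both partners if the process is concerted), and no new stereocentre survives because C4a, C5, C8 and C8a all become sp2. The selectivity needed is regiochemical and comes from the polarity match between the most nucleophilic diene carbon and the beta carbon C8a of the enone, so that the prenyl group can only arrive at C8 and never at C6. C2 and C3 should pass unchanged because no strong base is present and trans is the stable arrangement, and the prenyl groups and TBS ethers are spectators towards catalytic TMSOTf buffered by the hindered pyridine.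

Step 11
Reactants: 20 3-O-TBS-4'-O-TBS-lespedezaflavanone C
Product: 21 lespedezaflavanone C
Conditions: HF·pyridine, pyridine, THF, 0 °C → rt
Reagents that add atoms: none
Why: Fluoride-induced cleavage of the aryl and the secondary silyl ether in one operation under buffered, non-basic conditions, so that neither the ring C stereocentres (prone to base-induced opening at C2) nor the acid-sensitive ortho-prenyl phenols should be endangered.

**Compound list**

1 | 4-hydroxybenzaldehyde | O=Cc1ccc(O)cc1 | starting material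
2 | prenyl bromide (1-bromo-3-methylbut-2-ene) | CC(C)=CCBr | starting material
3 | 4-hydroxy-3-(3-methylbut-2-en-1-yl)benzaldehyde | CC(C)=CCc1cc(C=O)ccc1O | intermediate
4 | 4-(tert-butyldimethylsilyloxy)-3-(3-methylbut-2-en-1-yl)benzaldehyde | CC(C)=CCc1cc(C=O)ccc1O[Si](C)(C)C(C)(C)C | intermediate
5 | (E)-1-methoxy-3-(trimethylsilyloxy)buta-1,3-diene | CO/C=C/C(=C)O[Si](C)(C)C | starting material
6 | (1E,5S)-5-Ar-1-methoxy-5-(trimethylsilyloxy)pent-1-en-3-one | CC(C)=CCc1cc([C@@H](O[Si](C)(C)C)CC(=O)/C=C/OC)ccc1O[Si](C)(C)C(C)(C)C | intermediate (not isolated)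
7 | (2S)-2-[4-(tert-butyldimethylsilyloxy)-3-prenylphenyl]-2,3-dihydro-4H-pyran-4-one | CC(C)=CCc1cc([C@H]2OC=CC(=O)C2)ccc1O[Si](C)(C)C(C)(C)C | intermediate
8 | sodium (2S)-2-Ar-2H-pyran-4-olate | CC(C)=CCc1cc([C@H]2OC=CC([O-])=C2)ccc1O[Si](C)(C)C(C)(C)C.[Na+] | intermediate (not isolated)
9 | (2R,3R)-2-Ar-3-hydroxy-2,3-dihydro-4H-pyran-4-one | CC(C)=CCc1cc([C@H]2OC=CC(=O)[C@@H]2O)ccc1O[Si](C)(C)C(C)(C)C | intermediate
10 | (2R,3R)-2-Ar-3-(tert-butyldimethylsilyloxy)-2,3-dihydro-4H-pyran-4-one | CC(C)=CCc1cc([C@H]2OC=CC(=O)[C@@H]2O[Si](C)(C)C(C)(C)C)ccc1O[Si](C)(C)C(C)(C)C | intermediate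
11 | (2R,3R)-5-bromo-3-(tert-butyldimethylsilyloxy)-2-[4-(tert-butyldimethylsilyloxy)-3-prenylphenyl]-2,3-dihydro-4H-pyran-4-one | CC(C)=CCc1cc([C@H]2OC=C(Br)C(=O)[C@@H]2O[Si](C)(C)C(C)(C)C)ccc1O[Si](C)(C)C(C)(C)C | intermediate
12 | methyl acetoacetate | COC(=O)CC(C)=O | starting material
13 | dilithium 1-methoxybuta-1,3-diene-1,3-diolate (acetoacetate dianion) | [Li+].[Li+].COC([O-])=CC(=C)[O-] | intermediate (not isolated)
14 | methyl 7-methyl-3-oxooct-6-enoate | COC(=O)CC(=O)CCC=C(C)C | intermediate
15 | methyl (2Z)-7-methyl-3-(trimethylsilyloxy)octa-2,6-dienoate | COC(=O)/C=C(\O[Si](C)(C)C)CCC=C(C)C | intermediate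
16 | lithium dienolate of 15 (lithium 1-methoxy-7-methyl-3-(trimethylsilyloxy)octa-1,3,6-trien-1-olate) | [Li+].CO/C([O-])=C\C(O[Si](C)(C)C)=C\CC=C(C)C | intermediate (not isolated)
17 | (1E,3Z)-1-methoxy-7-methyl-1,3-bis(trimethylsilyloxy)octa-1,3,6-triene | CO/C(O[Si](C)(C)C)=C\C(O[Si](C)(C)C)=C\CC=C(C)C | intermediate
18 | (2R,3R)-2-Ar-4a-bromo-3-(tert-butyldimethylsilyloxy)-5-methoxy-8-prenyl-5,7-bis(trimethylsilyloxy)-2,3,4a,5,8,8a-hexahydrochromen-4-one (mixture at C4a, C5, C8, C8a) | CC(C)=CCc1cc([C@H]2OC3C(CC=C(C)C)C(O[Si](C)(C)C)=CC(OC)(O[Si](C)(C)C)C3(Br)C(=O)[C@@H]2O[Si](C)(C)C(C)(C)C)ccc1O[Si](C)(C)C(C)(C)C | intermediate (not isolated)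
19 | (2R,3R)-2-Ar-3-(tert-butyldimethylsilyloxy)-5-hydroxy-8-prenyl-7-(trimethylsilyloxy)chroman-4-one | CC(C)=CCc1cc([C@H]2Oc3c(CC=C(C)C)c(O[Si](C)(C)C)cc(O)c3C(=O)[C@@H]2O[Si](C)(C)C(C)(C)C)ccc1O[Si](C)(C)C(C)(C)C | intermediate (not isolated)
20 | (2R,3R)-3-(tert-butyldimethylsilyloxy)-2-[4-(tert-butyldimethylsilyloxy)-3-prenylphenyl]-5,7-dihydroxy-8-prenylchroman-4-one | CC(C)=CCc1cc([C@H]2Oc3c(CC=C(C)C)c(O)cc(O)c3C(=O)[C@@H]2O[Si](C)(C)C(C)(C)C)ccc1O[Si](C)(C)C(C)(C)C | intermediate
21 | lespedezaflavanone C, (2R,3R)-3,5,7-trihydroxy-2-(4-hydroxy-3-prenylphenyl)-8-prenylchroman-4-one | CC(C)=CCc1cc([C@H]2Oc3c(CC=C(C)C)c(O)cc(O)c3C(=O)[C@@H]2O)ccc1O | target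

**Step count and risks**

Total step count: 11. Longest linear sequence: 8 steps (steps 1–6, 10, 11); the diene arm is 3 steps (7–9).

Steps most likely to fail:

1. Step 10 (proposed new method). The push–pull bromo enone may be too weak an acceptor, so that the diene is lost to desilylation before it adds. Bromine may also be transferred from C4a to the silyl diene, or O1 may be expelled from C8a by beta-elimination, before ring A aromatises. The fallback uses known chalcone chemistry, sets out from 3 and returns at 21.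
 - Aldehyde 3 is protected (MOMCl, iPr2NEt) as 4-(methoxymethoxy)-3-prenylbenzaldehyde F1.
 - Commercial 2,4,6-trihydroxyacetophenone is C-prenylated with 2 (DBU, THF) to 1-(2,4,6-trihydroxy-3-prenylphenyl)ethanone F2.
 - The 4- and 6-hydroxyls of F2 are protected (MOMCl, iPr2NEt; the chelated, flanked 2-hydroxyl stays free) to give 1-[2-hydroxy-4,6-bis(methoxymethoxy)-3-prenylphenyl]ethanone F3.
 - The remaining hydroxyl is allylated (allyl bromide, K2CO3, DMF) to give 1-[2-(allyloxy)-4,6-bis(methoxymethoxy)-3-prenylphenyl]ethanone F4.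
 - Claisen–Schmidt condensation of F4 with F1 (KOH, EtOH) should give the E chalcone F5.
 - Juliá–Colonna epoxidation (poly-L-leucine, urea–H2O2, DBU, THF) is nucleophilic and spares the prenyl groups; it should give the (2R,3S)-epoxy ketone F6.
 - Deallylation (Pd(PPh3)4, morpholine, THF) frees the ring A phenol next to the prenyl group, giving phenol epoxide F7.
 - This phenol opens the epoxide at the benzylic carbon with inversion (6-endo, MgBr2·OEt2) to the 2,3-trans tris-MOM dihydroflavonol F8. Only the 8-prenyl isomer can form because no other ring A hydroxyl is free.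
 - Methanolysis (HCl, MeOH, rt) removes the three MOM groups and gives 21.

2. Step 6. Electrophilic bromine may attack the ring B prenyl double bond (bromonium formation or allylic bromination) in competition with C5 of the vinylogous ester. The fallback sets out from 10 and returns at 20. Pyridine-mediated alpha-iodination (I2, pyridine, CH2Cl2, rt) proceeds by amine addition–elimination at the enone and does not consume isolated alkenes; it should give (2R,3R)-2-Ar-3-(tert-butyldimethylsilyloxy)-5-iodo-2,3-dihydro-4H-pyran-4-one F9. F9 takes the place of 11 in step 10, where HI is lost instead of HBr.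

3. Step 4. The enolate may fragment by opening of ring C, add to the sulfonyl imine released by the oxidant, or be hydroxylated with poor facial selectivity. The fallback sets out from 7 and returns at 9. Soft enolisation (TBSOTf, Et3N, CH2Cl2, 0 °C) gives the silyl dienol ether (2S)-2-Ar-4-(tert-butyldimethylsilyloxy)-2H-pyran F10. Rubottom oxidation with dimethyldioxirane (acetone, −78 °C) should epoxidise the far more electron-rich silyl enol ether on the face opposite the aryl group, giving the silyloxy epoxide F11. Citric acid in THF/H2O opens F11 to 9.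

**Further compounds**

F1 | step 10 | 4-(methoxymethoxy)-3-(3-methylbut-2-en-1-yl)benzaldehyde | COCOc1ccc(C=O)cc1CC=C(C)C
F2 | step 10 | 1-[2,4,6-trihydroxy-3-(3-methylbut-2-en-1-yl)phenyl]ethanone | CC(=O)c1c(O)cc(O)c(CC=C(C)C)c1O
F3 | step 10 | 1-[2-hydroxy-4,6-bis(methoxymethoxy)-3-(3-methylbut-2-en-1-yl)phenyl]ethanone | CC(=O)c1c(OCOC)cc(OCOC)c(CC=C(C)C)c1O
F4 | step 10 | 1-[2-(allyloxy)-4,6-bis(methoxymethoxy)-3-(3-methylbut-2-en-1-yl)phenyl]ethanone | CC(=O)c1c(OCOC)cc(OCOC)c(CC=C(C)C)c1OCC=C
F5 | step 10 | (E)-1-[2-(allyloxy)-4,6-bis(methoxymethoxy)-3-prenylphenyl]-3-[4-(methoxymethoxy)-3-prenylphenyl]prop-2-en-1-one | COCOc1ccc(/C=C/C(=O)c2c(OCOC)cc(OCOC)c(CC=C(C)C)c2OCC=C)cc1CC=C(C)C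
F6 | step 10 | [2-(allyloxy)-4,6-bis(methoxymethoxy)-3-prenylphenyl][(2R,3S)-3-[4-(methoxymethoxy)-3-prenylphenyl]oxiran-2-yl]methanone | O=C([C@@H]1O[C@H]1c1ccc(OCOC)c(CC=C(C)C)c1)c1c(OCOC)cc(OCOC)c(CC=C(C)C)c1OCC=C
F7 | step 10 | [2-hydroxy-4,6-bis(methoxymethoxy)-3-prenylphenyl][(2R,3S)-3-[4-(methoxymethoxy)-3-prenylphenyl]oxiran-2-yl]methanone | O=C([C@@H]1O[C@H]1c1ccc(OCOC)c(CC=C(C)C)c1)c1c(OCOC)cc(OCOC)c(CC=C(C)C)c1O
F8 | step 10 | (2R,3R)-3-hydroxy-5,7-bis(methoxymethoxy)-2-[4-(methoxymethoxy)-3-prenylphenyl]-8-prenylchroman-4-one | COCOc1ccc([C@H]2Oc3c(CC=C(C)C)c(OCOC)cc(OCOC)c3C(=O)[C@@H]2O)cc1CC=C(C)C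
F9 | step 6 | (2R,3R)-3-(tert-butyldimethylsilyloxy)-2-[4-(tert-butyldimethylsilyloxy)-3-prenylphenyl]-5-iodo-2,3-dihydro-4H-pyran-4-one | CC(C)=CCc1cc([C@H]2OC=C(I)C(=O)[C@@H]2O[Si](C)(C)C(C)(C)C)ccc1O[Si](C)(C)C(C)(C)C
F10 | step 4 | (2S)-4-(tert-butyldimethylsilyloxy)-2-[4-(tert-butyldimethylsilyloxy)-3-prenylphenyl]-2H-pyran | CC(C)=CCc1cc([C@H]2OC=CC(O[Si](C)(C)C(C)(C)C)=C2)ccc1O[Si](C)(C)C(C)(C)C
F11 | step 4 | (2R)-2-Ar-4-(tert-butyldimethylsilyloxy)-3,4-epoxy-3,4-dihydro-2H-pyran, epoxide oxygen on the face opposite the aryl group | CC(C)=CCc1cc([C@H]2OC=C[C@]3(O[Si](C)(C)C(C)(C)C)O[C@H]23)ccc1O[Si](C)(C)C(C)(C)C
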